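**Retrosynthetic overview**
Feature: the benzene ring of the indenone (C3a, C4, C5, C6, C7, C7a). Its edge C4–C5(H)–C6(azulenyl)–C7(CH3) is the imprint of a methyl-substituted vinylketene (C4 = ketene carbonyl carbon, C7 = ketene α-carbon) and a terminal azulenyl alkyne (C5, C6). The vinyl part of the ketene (C7a=C3a) already sits in the five-membered ring.
Endgame: C4–CHO from C4–OTf, which comes from C4–OH (the annulation phenol); C2=C3 from the trans-indanone (Saegusa–Ito); C1=O from a C1 silyl ether.
Key disconnection: C7–C7a (Wolff shift), C4–C5 and C6–C7 ([2+2]) and C3a–C4 (six-electron closure). This leads back to a cyclopentenyl 2-diazopropanoyl ketone and 3-ethynylguaiazulene.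
C1 is held as a silyl ether, not as the ketone, through diazo transfer and annulation. With a C1 ketone, C2–H and the vinylogous C3–H would be deprotonated before the ethyl CH2, and the diazo ketone would be an alkylidene-1,3-dicarbonyl compound prone to conjugate addition and dimerisation.
Ring order: five-membered ring first (C2–C3 by Ireland–Claisen, C3a=C7a by cross metathesis with ethyl vinyl ketone, C1–C7a by intramolecular Morita–Baylis–Hillman), benzene ring second. Both azulene units come from guaiazulene.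

Key step: step 11

Remark on the chemistry: the target has no stereocentre, so every stereocentre below is transient; chiral compounds are racemic with one enantiomer drawn, the carbinol carbon that becomes C1 is carried as a mixture of epimers (left open in the SMILES), ring atoms are given in indenone numbering, and guaiazulen-3-yl means 5-isopropyl-3,8-dimethylazulen-1-yl.

**Route**

Step 1
Reactants: 1 guaiazulene
Product: 3 guaiazulene-3-carbaldehyde, via iminium salt 2 (not isolated)
Conditions: POCl3, DMF, 0 → 25 °C; then aq NaOH, 0 °C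
Reagents that add atoms: N,N-dimethylformamide CN(C)C=O (formyl carbon); water O (carbonyl oxygen)
Why: Vilsmeier–Haack formylation: the chloroiminium ion attacks C3, the only free nucleophilic position of the five-membered azulene ring, and basic hydrolysis of 2 releases the aldehyde.

Step 2
Reactants: 3 guaiazulene-3-carbaldehyde
Product: 4 3-ethynylguaiazulene
Conditions: Me3SiCHN2, LiN(iPr)2, THF, −78 °C; add 3; −78 → 25 °C; H2O
Reagents that add atoms: (trimethylsilyl)diazomethane C[Si](C)(C)C=[N+]=[N-]
Why: Colvin homologation (aldehyde to terminal alkyne with lithiated trimethylsilyldiazomethane): the reagent is nucleophilic enough for this donor-deactivated aldehyde and, unlike a Corey–Fuchs sequence, brings no halogenating agent near the azulene; 4 is stored cold under argon and used soon.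

Step 3
Reactants: 1 guaiazulene; 5 ethyl diazoacetate
Product: 6 ethyl 2-(guaiazulen-3-yl)acetate
Conditions: [Cu(MeCN)4]PF6 (5 mol %), CH2Cl2, 25 °C, 5 added over 6 h
Reagents that add atoms: none
Why: Copper-carbenoid C–H functionalisation, a known reaction of azulene and guaiazulene with diazoacetates: nucleophilic C3 attacks the electrophilic carbenoid and a proton shift restores the azulene, while slow addition of 5 limits carbene dimerisation.

Step 4
Reactants: 6 ethyl 2-(guaiazulen-3-yl)acetate; 7 (E)-but-2-en-1-ol (crotyl alcohol)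
Product: 8 (E)-but-2-enyl 2-(guaiazulen-3-yl)acetate
Conditions: Ti(OiPr)4 (10 mol %), 7 (5 equiv), toluene, 110 °C, EtOH distilled off
Reagents that add atoms: none
Why: Titanate-catalysed transesterification under neutral conditions, driven by removal of ethanol, leaves the azulene and the (E)-alkene untouched.

Step 5
Reactants: 8 (E)-but-2-enyl 2-(guaiazulen-3-yl)acetate
Product: 11 (2R*,3R*)-2-(guaiazulen-3-yl)-3-methylpent-4-enoic acid (syn; racemic), via silyl ketene acetal 9 (not isolated), via trimethylsilyl ester 10 (not isolated)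
Conditions: LiN(iPr)2, THF–DMPU (4:1), −78 °C; Me3SiCl; −78 → 40 °C; then 1 M aq HCl
Reagents that add atoms: chlorotrimethylsilane C[Si](C)(C)Cl (silyl group stands only in 9 and 10)
Why: Ireland–Claisen rearrangement: enolisation in THF–DMPU should place the azulenyl group cis to the metal-bound oxygen and give (Z)-ketene acetal 9, whose chair transition state with the (E)-crotyl unit forms C2–C3 and sets both new stereocentres syn (trans in the later ring); both are erased in step 15, so this control only keeps the intermediates homogeneous.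

Step 6
Reactants: 11 (2R*,3R*)-2-(guaiazulen-3-yl)-3-methylpent-4-enoic acid
Product: 13 (2R*,3R*)-2-(guaiazulen-3-yl)-3-methylpent-4-enal, via acyl imidazolide 12 (not isolated)
Conditions: 1,1'-carbonyldiimidazole, CH2Cl2, 25 °C; then iBu2AlH (2.1 equiv), −78 °C; aq potassium sodium tartrate
Reagents that add atoms: 1,1'-carbonyldiimidazole O=C(n1ccnc1)n1ccnc1 (imidazolyl group stands only in 12)
Why: Activation as the acyl imidazolide and low-temperature hydride reduction to a tetrahedral aluminate that collapses to the aldehyde only on work-up, a known one-flask acid-to-aldehyde reduction; −78 °C spares the terminal alkene and limits epimerisation next to the azulene.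

Step 7
Reactants: 13 (2R*,3R*)-2-(guaiazulen-3-yl)-3-methylpent-4-enal; 14 pent-1-en-3-one (ethyl vinyl ketone)
Product: 15 (2R*,3R*,4E)-2-(guaiazulen-3-yl)-3-methyl-6-oxooct-4-enal
Conditions: 14 (3 equiv), second-generation Hoveyda–Grubbs catalyst (5 mol %), CH2Cl2, 40 °C
Reagents that add atoms: none
Why: Olefin cross metathesis of a terminal alkene with an electron-poor vinyl ketone, a pairing that is selective for the (E)-enone and tolerates aldehydes; it forms the future C3a=C7a bond and brings in C7a, C4, C7 and the C7 methyl group.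

Step 8
Reactants: 15 (2R*,3R*,4E)-2-(guaiazulen-3-yl)-3-methyl-6-oxooct-4-enal
Product: 16 1-[3,4-trans-4-(guaiazulen-3-yl)-5-hydroxy-3-methylcyclopent-1-en-1-yl]propan-1-one (racemic; carbinol epimers)
Conditions: PMe3 (0.3 equiv), CH2Cl2 (0.05 M), 25 °C
Reagents that add atoms: none
Why: Intramolecular Morita–Baylis–Hillman reaction: the phosphine adds to the enone β-carbon, the enolate carbon closes the five-membered ring onto the aldehyde (5-exo aldol, C1–C7a) and the phosphine is expelled, which leaves C1 as a carbinol and the side chain as the ethyl ketone; the new carbinol centre is not controlled because it becomes the carbonyl carbon in step 14.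

Step 9
Reactants: 16 1-[3,4-trans-4-(guaiazulen-3-yl)-5-hydroxy-3-methylcyclopent-1-en-1-yl]propan-1-one
Product: 17 1-[3,4-trans-5-(tert-butyldimethylsilyloxy)-4-(guaiazulen-3-yl)-3-methylcyclopent-1-en-1-yl]propan-1-one
Conditions: tBuMe2SiOTf, 2,6-lutidine, CH2Cl2, −78 → 0 °C
Reagents that add atoms: tert-butyldimethylsilyl triflate CC(C)(C)[Si](C)(C)OS(=O)(=O)C(F)(F)F
Why: Silylation of a hindered secondary allylic alcohol with a silyl triflate and a non-nucleophilic base; the ether removes the hydroxyl group that would otherwise consume base in step 10 and trap the ketene in step 11.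

Step 10
Reactants: 17 1-[3,4-trans-5-(tert-butyldimethylsilyloxy)-4-(guaiazulen-3-yl)-3-methylcyclopent-1-en-1-yl]propan-1-one
Product: 19 2-diazo-1-[3,4-trans-5-(tert-butyldimethylsilyloxy)-4-(guaiazulen-3-yl)-3-methylcyclopent-1-en-1-yl]propan-1-one, via trifluoroacetyl diketone 18 (not isolated)
Conditions: LiN(SiMe3)2, THF, −78 °C; CF3CO2CH2CF3, −78 °C; 5% aq HCl wash; crude 18, MsN3, Et3N, H2O (1 equiv), MeCN, 25 °C
Reagents that add atoms: methanesulfonyl azide CS(=O)(=O)N=[N+]=[N-]; 2,2,2-trifluoroethyl trifluoroacetate O=C(OCC(F)(F)F)C(F)(F)F (trifluoroacetyl group stands only in 18)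
Why: Detrifluoroacetylative diazo transfer: with C1 at the ether level the ethyl CH2 is the only α-position bearing hydrogen, so kinetic enolisation, Claisen-type trifluoroacetylation to 18 and reaction with mesyl azide, which cleaves the trifluoroacetyl group, put the diazo group on the methyl-bearing carbon.

Step 11
Reactants: 19 2-diazo-1-[3,4-trans-5-(tert-butyldimethylsilyloxy)-4-(guaiazulen-3-yl)-3-methylcyclopent-1-en-1-yl]propan-1-one; 4 3-ethynylguaiazulene
Product: 24 2,3-trans-1-(tert-butyldimethylsilyloxy)-2,6-bis(guaiazulen-3-yl)-3,7-dimethylindan-4-ol (racemic; C1 epimers), via vinylketene 20 (not isolated), via cyclobutenone 21 (not isolated), via dienylketene 22 (not isolated), via cyclohexadienone 23 (not isolated)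
Conditions: 4 (3 equiv), ClCH2CH2Cl (0.05 M), argon, 440 nm LEDs, 20 °C; then 80 °C in the dark
Reagents that add atoms: none
Why: Proposed new method: blue light, chosen to fall in the window between the two azulene absorption bands, expels N2 from 19 with 1,2-shift of the cyclopentenyl carbon (Wolff rearrangement, C7–C7a) to vinylketene 20, whose carbonyl carbon is attacked by the terminal carbon of 4, so that a stepwise [2+2] addition (C4–C5, then C6–C7) gives cyclobutenone 21. Heating opens 21 in a conrotatory four-electron step to dienylketene 22, and the benzene ring is closed by a disrotatory six-electron electrocyclisation of the ketene carbon onto the cyclopentene CH (C3a–C4) to dienone 23, which tautomerises to phenol 24. The closest known reaction is the Danheiser benzannulation in its diazo ketone form, which has been run with alkynyl ethers, alkynyl thioethers, ynamines and ynamides but not with an aryl alkyne, whereas 19 is of the cycloalkenyl diazo ketone type used there. The extension rests on the fact that attack through the alkyne terminus leaves a vinyl cation delocalised as an azulenium (tropylium-type) ion, the same polarisation that lets 1-azulenyl alkynes undergo stepwise [2+2] addition to tetracyanoethene. The only selectivity needed is the orientation of this addition, and the azulene donor secures it by placing H at C5 and the azulenyl group at C6 next to the methyl-bearing C7, while the reversible opening of 21 funnels the material through the isomer of 22 that can cyclise. No stereocentre is created in 24 (the quaternary carbon of 21 and C3a–H of 23 are lost again), C2 and C3 are untouched, and the C1 silyl ether keeps the ketene free of an internal hydroxyl nucleophile and the alkene free of a second acceptor group.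

Step 12
Reactants: 24 2,3-trans-1-(tert-butyldimethylsilyloxy)-2,6-bis(guaiazulen-3-yl)-3,7-dimethylindan-4-ol
Product: 25 2,3-trans-2,6-bis(guaiazulen-3-yl)-3,7-dimethylindane-1,4-diol (C1 epimers)
Conditions: Bu4NF (3 equiv), THF, 25 → 40 °C
Reagents that add atoms: none
Why: Fluoride-induced Si–O cleavage, placed before the triflation so that fluoride never meets the aryl triflate.

Step 13
Reactants: 25 2,3-trans-2,6-bis(guaiazulen-3-yl)-3,7-dimethylindane-1,4-diol
Product: 26 2,3-trans-2,6-bis(guaiazulen-3-yl)-1-hydroxy-3,7-dimethylindan-4-yl trifluoromethanesulfonate (C1 epimers)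
Conditions: PhNTf2 (1.1 equiv), Et3N, CH2Cl2, 0 → 25 °C
Reagents that add atoms: N-phenylbis(trifluoromethanesulfonimide) O=S(=O)(N(c1ccccc1)S(=O)(=O)C(F)(F)F)C(F)(F)F
Why: Chemoselective O-sulfonylation: under amine base PhNTf2 reacts with the phenoxide and leaves the hindered secondary alcohol alone.

Step 14
Reactants: 26 2,3-trans-2,6-bis(guaiazulen-3-yl)-1-hydroxy-3,7-dimethylindan-4-yl trifluoromethanesulfonate
Product: 27 trans-2,6-bis(guaiazulen-3-yl)-3,7-dimethyl-1-oxoindan-4-yl trifluoromethanesulfonate (racemic)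
Conditions: Dess–Martin periodinane, CH2Cl2, 0 → 25 °C
Reagents that add atoms: none
Why: Dess–Martin oxidation of the benzylic alcohol merges the two C1 epimers into one ketone; C2 is now epimerisable and should rest in the trans arrangement.

Step 15
Reactants: 27 trans-2,6-bis(guaiazulen-3-yl)-3,7-dimethyl-1-oxoindan-4-yl trifluoromethanesulfonate
Product: 29 2,6-bis(guaiazulen-3-yl)-3,7-dimethyl-1-oxo-1H-inden-4-yl trifluoromethanesulfonate, via silyl enol ether 28 (not isolated)
Conditions: Me3SiOTf, Et3N, CH2Cl2, 0 °C; crude 28, Pd(OAc)2 (1.1 equiv), MeCN, 25 → 40 °C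
Reagents that add atoms: trimethylsilyl triflate C[Si](C)(C)OS(=O)(=O)C(F)(F)F (silyl group stands only in 28)
Why: Saegusa–Ito dehydrogenation: C2–H is the only enolisable hydrogen, so soft enolisation gives 28 alone, divalent palladium forms the enolate on the face opposite the C3 methyl group, which is the face of C3–H, and syn β-hydride elimination gives the tetrasubstituted C2=C3 bond and removes the last two stereocentres; without phosphine the aryl triflate should stay intact.

Step 16
Reactants: 29 2,6-bis(guaiazulen-3-yl)-3,7-dimethyl-1-oxo-1H-inden-4-yl trifluoromethanesulfonate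
Product: 30 2,6-bis(guaiazulen-3-yl)-3,7-dimethyl-1-oxo-1H-indene-4-carbaldehyde (CNP0222726.0)
Conditions: Pd(OAc)2 (5 mol %), dppp (5 mol %), CO (1 atm), Et3SiH (2 equiv, syringe pump), Et3N, DMF, 70 °C
Reagents that add atoms: carbon monoxide [C-]#[O+]
Why: Palladium-catalysed reductive carbonylation of an aryl triflate: oxidative addition to zerovalent palladium, CO insertion and hydride transfer from the silane give the aldehyde, and slow addition of Et3SiH together with the hindered tetrasubstituted C2=C3 bond should hold back conjugate reduction of the indenone.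

**Compound list**
1 | guaiazulene (7-isopropyl-1,4-dimethylazulene) | Cc1ccc2c(C)ccc(C(C)C)cc1-2 | starting material
2 | N,N-dimethyl(guaiazulen-3-yl)methaniminium dichlorophosphate | C[N+](C)=Cc1cc(C)c2cc(C(C)C)ccc(C)c1-2.[O-]P(=O)(Cl)Cl | intermediate (not isolated)
3 | guaiazulene-3-carbaldehyde | O=Cc1cc(C)c2cc(C(C)C)ccc(C)c1-2 | intermediate
4 | 3-ethynylguaiazulene | C#Cc1cc(C)c2cc(C(C)C)ccc(C)c1-2 | intermediate
5 | ethyl diazoacetate | CCOC(=O)C=[N+]=[N-] | starting material
6 | ethyl 2-(guaiazulen-3-yl)acetate | CCOC(=O)Cc1cc(C)c2cc(C(C)C)ccc(C)c1-2 | intermediate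
7 | (E)-but-2-en-1-ol (crotyl alcohol) | C/C=C/CO | starting material
8 | (E)-but-2-enyl 2-(guaiazulen-3-yl)acetate | C/C=C/COC(=O)Cc1cc(C)c2cc(C(C)C)ccc(C)c1-2 | intermediate
9 | (Z)-1-[(E)-but-2-enyloxy]-2-(guaiazulen-3-yl)-1-(trimethylsilyloxy)ethene (azulenyl cis to OSiMe3) | C/C=C/CO/C(O[Si](C)(C)C)=C/c1cc(C)c2cc(C(C)C)ccc(C)c1-2 | intermediate (not isolated)
10 | trimethylsilyl (2R*,3R*)-2-(guaiazulen-3-yl)-3-methylpent-4-enoate | C=C[C@@H](C)[C@H](c1cc(C)c2cc(C(C)C)ccc(C)c1-2)C(=O)O[Si](C)(C)C | intermediate (not isolated)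
11 | (2R*,3R*)-2-(guaiazulen-3-yl)-3-methylpent-4-enoic acid (syn, racemic) | C=C[C@@H](C)[C@H](c1cc(C)c2cc(C(C)C)ccc(C)c1-2)C(=O)O | intermediate
12 | 1-[(2R*,3R*)-2-(guaiazulen-3-yl)-3-methylpent-4-enoyl]imidazole | C=C[C@@H](C)[C@H](c1cc(C)c2cc(C(C)C)ccc(C)c1-2)C(=O)n3ccnc3 | intermediate (not isolated)
13 | (2R*,3R*)-2-(guaiazulen-3-yl)-3-methylpent-4-enal | C=C[C@@H](C)[C@H](c1cc(C)c2cc(C(C)C)ccc(C)c1-2)C=O | intermediate
14 | pent-1-en-3-one (ethyl vinyl ketone) | C=CC(=O)CC | starting material
15 | (2R*,3R*,4E)-2-(guaiazulen-3-yl)-3-methyl-6-oxooct-4-enal | CCC(=O)/C=C/[C@@H](C)[C@H](c1cc(C)c2cc(C(C)C)ccc(C)c1-2)C=O | intermediate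
16 | 1-[3,4-trans-4-(guaiazulen-3-yl)-5-hydroxy-3-methylcyclopent-1-en-1-yl]propan-1-one (carbinol epimers) | CCC(=O)C1=C[C@@H](C)[C@H](c2cc(C)c3cc(C(C)C)ccc(C)c2-3)C1O | intermediate
17 | 1-[3,4-trans-5-(tert-butyldimethylsilyloxy)-4-(guaiazulen-3-yl)-3-methylcyclopent-1-en-1-yl]propan-1-one | CCC(=O)C1=C[C@@H](C)[C@H](c2cc(C)c3cc(C(C)C)ccc(C)c2-3)C1O[Si](C)(C)C(C)(C)C | intermediate
18 | 4,4,4-trifluoro-2-methyl-1-[3,4-trans-5-(tert-butyldimethylsilyloxy)-4-(guaiazulen-3-yl)-3-methylcyclopent-1-en-1-yl]butane-1,3-dione | CC(C(=O)C(F)(F)F)C(=O)C1=C[C@@H](C)[C@H](c2cc(C)c3cc(C(C)C)ccc(C)c2-3)C1O[Si](C)(C)C(C)(C)C | intermediate (not isolated)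
19 | 2-diazo-1-[3,4-trans-5-(tert-butyldimethylsilyloxy)-4-(guaiazulen-3-yl)-3-methylcyclopent-1-en-1-yl]propan-1-one (key-step precursor, C1 masked as silyl ether) | CC(=[N+]=[N-])C(=O)C1=C[C@@H](C)[C@H](c2cc(C)c3cc(C(C)C)ccc(C)c2-3)C1O[Si](C)(C)C(C)(C)C | intermediate
20 | 2-[3,4-trans-5-(tert-butyldimethylsilyloxy)-4-(guaiazulen-3-yl)-3-methylcyclopent-1-en-1-yl]prop-1-en-1-one (vinylketene) | CC(=C=O)C1=C[C@@H](C)[C@H](c2cc(C)c3cc(C(C)C)ccc(C)c2-3)C1O[Si](C)(C)C(C)(C)C | intermediate (not isolated)
21 | 3-(guaiazulen-3-yl)-4-methyl-4-[3,4-trans-5-(tert-butyldimethylsilyloxy)-4-(guaiazulen-3-yl)-3-methylcyclopent-1-en-1-yl]cyclobut-2-en-1-one (quaternary carbon: both configurations) | O=C1C=C(c2cc(C)c3cc(C(C)C)ccc(C)c2-3)C1(C)C4=C[C@@H](C)[C@H](c5cc(C)c6cc(C(C)C)ccc(C)c5-6)C4O[Si](C)(C)C(C)(C)C | intermediate (not isolated)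
22 | 3-(guaiazulen-3-yl)-4-[3,4-trans-5-(tert-butyldimethylsilyloxy)-4-(guaiazulen-3-yl)-3-methylcyclopent-1-en-1-yl]penta-1,3-dien-1-one (ketenyl and cyclopentenyl groups cis on the C3=C4 bond) | O=C=C/C(c2cc(C)c3cc(C(C)C)ccc(C)c2-3)=C(/C)C4=C[C@@H](C)[C@H](c5cc(C)c6cc(C(C)C)ccc(C)c5-6)C4O[Si](C)(C)C(C)(C)C | intermediate (not isolated)
23 | 1-(tert-butyldimethylsilyloxy)-2,6-bis(guaiazulen-3-yl)-3,7-dimethyl-1,2,3,3a-tetrahydro-4H-inden-4-one (2,3-trans; C3a open) | C[C@H]1[C@H](c3cc(C)c4cc(C(C)C)ccc(C)c3-4)C(O[Si](C)(C)C(C)(C)C)C2=C(C)C(c5cc(C)c6cc(C(C)C)ccc(C)c5-6)=CC(=O)C21 | intermediate (not isolated)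
24 | 2,3-trans-1-(tert-butyldimethylsilyloxy)-2,6-bis(guaiazulen-3-yl)-3,7-dimethylindan-4-ol (key-step product, C1 masked as silyl ether) | C[C@H]1[C@H](c3cc(C)c4cc(C(C)C)ccc(C)c3-4)C(O[Si](C)(C)C(C)(C)C)c2c(C)c(-c5cc(C)c6cc(C(C)C)ccc(C)c5-6)cc(O)c21 | intermediate
25 | 2,3-trans-2,6-bis(guaiazulen-3-yl)-3,7-dimethylindane-1,4-diol | C[C@H]1[C@H](c3cc(C)c4cc(C(C)C)ccc(C)c3-4)C(O)c2c(C)c(-c5cc(C)c6cc(C(C)C)ccc(C)c5-6)cc(O)c21 | intermediate
26 | 2,3-trans-2,6-bis(guaiazulen-3-yl)-1-hydroxy-3,7-dimethylindan-4-yl trifluoromethanesulfonate | C[C@H]1[C@H](c3cc(C)c4cc(C(C)C)ccc(C)c3-4)C(O)c2c(C)c(-c5cc(C)c6cc(C(C)C)ccc(C)c5-6)cc(OS(=O)(=O)C(F)(F)F)c21 | intermediate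
27 | trans-2,6-bis(guaiazulen-3-yl)-3,7-dimethyl-1-oxoindan-4-yl trifluoromethanesulfonate | C[C@H]1[C@H](c3cc(C)c4cc(C(C)C)ccc(C)c3-4)C(=O)c2c(C)c(-c5cc(C)c6cc(C(C)C)ccc(C)c5-6)cc(OS(=O)(=O)C(F)(F)F)c21 | intermediate
28 | 2,6-bis(guaiazulen-3-yl)-3,7-dimethyl-1-(trimethylsilyloxy)-3H-inden-4-yl trifluoromethanesulfonate (racemic at C3) | C[C@H]1C(c3cc(C)c4cc(C(C)C)ccc(C)c3-4)=C(O[Si](C)(C)C)c2c(C)c(-c5cc(C)c6cc(C(C)C)ccc(C)c5-6)cc(OS(=O)(=O)C(F)(F)F)c21 | intermediate (not isolated)
29 | 2,6-bis(guaiazulen-3-yl)-3,7-dimethyl-1-oxo-1H-inden-4-yl trifluoromethanesulfonate | CC1=C(c3cc(C)c4cc(C(C)C)ccc(C)c3-4)C(=O)c2c(C)c(-c5cc(C)c6cc(C(C)C)ccc(C)c5-6)cc(OS(=O)(=O)C(F)(F)F)c21 | intermediate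
30 | 2,6-bis(guaiazulen-3-yl)-3,7-dimethyl-1-oxo-1H-indene-4-carbaldehyde | CC1=C(c2cc(C)c3cc(C(C)C)ccc(C)c2-3)C(=O)c2c(C)c(-c3cc(C)c4cc(C(C)C)ccc(C)c3-4)cc(C=O)c21 | target

**Step count**
Total step count: 16. Longest linear sequence: 14 (steps 3 to 16, from guaiazulene). Steps 1 and 2 form the alkyne branch.

**Steps most likely to fail**

1. Step 11.
The addition of an aryl alkyne to the ketene may be too slow. The ketene would then be lost to dimerisation, to its own electrocyclic closure, to acylation of phenol already formed, or to traces of water. Nitrogen loss through a free carbene, followed by 1,2-hydride shift from the methyl group, may also compete with the Wolff shift.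
The fallback uses known chemistry, sets out from 19 and 1, and returns at 21.
- 19 is irradiated under the same light with ethoxyacetylene, an established ketenophile, and the mixture is not heated. This should stop the sequence at 3-ethoxy-4-methyl-4-(cyclopentenyl)cyclobut-2-en-1-one F1.
- In parallel, 1 is iodinated with N-iodosuccinimide to 3-iodoguaiazulene F2. This is used at once for iodine–magnesium exchange (iPrMgCl·LiCl, THF, −40 °C) to guaiazulen-3-ylmagnesium chloride F3.
- 1,2-Addition of F3 to the strained carbonyl group of F1 gives the tertiary cyclobutenol F4.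
- Dilute acid (aq oxalic acid or silica gel) converts this enol ether into the transposed enone with loss of ethanol (Stork–Danheiser-type carbonyl transposition). Because C4 of a cyclobutenone is bonded to both C1 and C3, the transposed product is 21 itself.
- Heating 21 in toluene at 80–110 °C then follows the route through 22 and 23 to 24.

2. Step 15.
Transfer of the crowded tetrasubstituted silyl enol ether to palladium may be slow, so that protodesilylation back to the ketone prevails. Electrophilic palladation or one-electron oxidation of the azulene rings by divalent palladium may also intervene.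
The fallback sets out from 27 and returns at 29.
- 27 is deprotonated with LiN(SiMe3)2 (THF, −78 °C) and the enolate is quenched with PhSeCl. Selenium should enter at C2 from the face opposite the C3 methyl group and give the α-phenylselanyl ketone F5, with selenium syn to C3–H.
- One equivalent of m-chloroperbenzoic acid at −78 °C gives the selenoxide F6.
- F6 undergoes syn elimination on warming to give 29.

3. Step 8.
Phosphine addition to the γ-branched enone may be slow. Enolisation of the α-azulenyl aldehyde or intermolecular enone coupling could then overtake ring closure.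
The fallback sets out from 13, bypasses 15, and returns at 16.
- Pent-1-yn-3-one is hydroaluminated with iBu2AlH in the presence of N-methylmorpholine N-oxide (THF, 0 °C) to the α-propanoylvinylalane F7, a stoichiometric equivalent of the Baylis–Hillman enolate.
- F7 adds to 13 to give the acyclic α-methylene-β-hydroxy ketone F8.
- Ring-closing metathesis of F8 (second-generation Grubbs catalyst, CH2Cl2, 40 °C) forms C3a=C7a and gives 16.

**Further compounds**
F1 | step 11 | 3-ethoxy-4-methyl-4-[3,4-trans-5-(tert-butyldimethylsilyloxy)-4-(guaiazulen-3-yl)-3-methylcyclopent-1-en-1-yl]cyclobut-2-en-1-one | CCOC1=CC(=O)C1(C)C2=C[C@@H](C)[C@H](c3cc(C)c4cc(C(C)C)ccc(C)c3-4)C2O[Si](C)(C)C(C)(C)C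
F2 | step 11 | 3-iodoguaiazulene | Ic1cc(C)c2cc(C(C)C)ccc(C)c1-2
F3 | step 11 | guaiazulen-3-ylmagnesium chloride | Cl[Mg]c1cc(C)c2cc(C(C)C)ccc(C)c1-2
F4 | step 11 | 3-ethoxy-1-(guaiazulen-3-yl)-4-methyl-4-[3,4-trans-5-(tert-butyldimethylsilyloxy)-4-(guaiazulen-3-yl)-3-methylcyclopent-1-en-1-yl]cyclobut-2-en-1-ol | CCOC1=CC(O)(c5cc(C)c6cc(C(C)C)ccc(C)c5-6)C1(C)C2=C[C@@H](C)[C@H](c3cc(C)c4cc(C(C)C)ccc(C)c3-4)C2O[Si](C)(C)C(C)(C)C
F5 | step 15 | 2,6-bis(guaiazulen-3-yl)-3,7-dimethyl-1-oxo-2-(phenylselanyl)indan-4-yl trifluoromethanesulfonate (Se trans to the C3 methyl group) | C[C@H]1[C@](c3cc(C)c4cc(C(C)C)ccc(C)c3-4)([Se]c7ccccc7)C(=O)c2c(C)c(-c5cc(C)c6cc(C(C)C)ccc(C)c5-6)cc(OS(=O)(=O)C(F)(F)F)c21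
F6 | step 15 | 2,6-bis(guaiazulen-3-yl)-3,7-dimethyl-1-oxo-2-(phenylseleninyl)indan-4-yl trifluoromethanesulfonate | C[C@H]1[C@](c3cc(C)c4cc(C(C)C)ccc(C)c3-4)([Se](=O)c7ccccc7)C(=O)c2c(C)c(-c5cc(C)c6cc(C(C)C)ccc(C)c5-6)cc(OS(=O)(=O)C(F)(F)F)c21
F7 | step 8 | diisobutyl(3-oxopent-1-en-2-yl)alane | CCC(=O)C(=C)[Al](CC(C)C)CC(C)C
F8 | step 8 | (6R*,7R*)-6-(guaiazulen-3-yl)-5-hydroxy-7-methyl-4-methylidenenon-8-en-3-one (carbinol epimers) | C=C[C@@H](C)[C@H](c1cc(C)c2cc(C(C)C)ccc(C)c1-2)C(O)C(=C)C(=O)CC
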